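The runs stem from a simulated flask on assumed constants; scatter was added.

Per cent of the E charged is the unit I read these runs in.

| flask | E | L | time |
|---|---|---|---|
| autumn | 0.120 M | 0.00120 M |  |
| summer | 0.0480 M | 0.00120 M |  |
| winter | 0.120 M | 0.00360 M |  |
| noon | 0.180 M | 0.00120 M |  |
| spring | 0.290 M | 0.00120 M | 150 min |

- autumn run (time / min: [J] / M): 30: 0.0322; 60: 0.0480; 90: 0.0526; 120: 0.0563; 150: 0.0565
- summer run (time / min: [J] / M): 30: 0.0116; 60: 0.0159; 90: 0.0221; 120: 0.0215; 150: 0.0217
- winter run (time / min: [J] / M): 30: 0.0508; 60: 0.0681; 90: 0.0732; 120: 0.0742; 150: 0.0752
- noon run (time / min: [J] / M): 30: 0.0482; 60: 0.0711; 90: 0.0807; 120: 0.0837; 150: 0.0861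

(scatter of a reading: 0.001 M)

- Overall: E -> J, with L as catalyst.
- Constant volume, constant temperature.
- What is held in complexes is read along with the free species.
- An order is taken over about fifteen percent of the charge, up and down.

* the exponent of [E] in the starting rate at the charge of the autumn run (at the point where two percent of the E have become J) (one fixed amount of J, the same in the runs compared)
* the exponent of [L] in the starting rate at the charge of the autumn run (at the point where two percent of the E have become J)
* J in the spring run at 150 min, as a share of the E charged

In that unit the runs at equal L nearly coincide. At 30 min the summer, autumn and noon runs stand at 24.2%, 26.8% and 26.8%, and the summer share carries a scatter of 2.08%. So J at a given time grows in step with the charge, and I take the order in E as 1.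

What to watch is the end share f, the J at which a run stops as a share of the E charged. I reach it two ways. The first is the last reading over the charge:

f = J(last) / E charged, which for the noon run is 47.8%

The second uses earlier readings. If the gap to the end shrinks by the same fraction in each equal step, and a and b are J at one time and at twice that time, then:

J(end) = a·a / (a + a − b)

With the readings at 60 min and 120 min, the noon run gives 48.0%, so the two ways agree. The winter run agrees too, at 62.7% and 62.3%.

The summer run parts them, at 45.2% against 51.1%. There the second way cheats: its bottom line is 0.01030 M with a scatter of 0.002236 M, an uncertainty of 21.7%, larger than the 4.61% of the last reading.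

For L, the first readings of the winter and autumn runs can't be compared as they stand. At 30 min the winter run has made 42.3% of its charge and the autumn run 26.8%, so their ratio of 1.58 compares amounts made, not starting rates. The same shrinking gap gives a starting rate, with t the time of reading a:

starting rate = J(end) · ln(a / (b − a)) / t

With the readings at 30 min and 60 min, the autumn run gives 0.00150 M min⁻¹ and the winter run 0.00277 M min⁻¹. A factor of 3.00 in L thus gives a factor of 1.85 in rate, so my order in L is 0.557. This is a reading that carries the scatter of those readings, and a mean across that whole factor in L, a wider step than the narrow span over which the order is asked. For the spring run I commit to the noon share, which means 0.139 M of J at 150 min.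

The forecast gives 1, 0.6 and 48.5%, on the ground that “extrapolating the plateau gives about 48–49%, and 150 min is essentially at the plateau”. Its order in L stands above mine.

The flask gives 1.0 in E, 0.48 in L and 47.1% for the spring run.

    L + E ⇌ LE, settled at all times (154.0 L mol⁻¹)
    LE + E ⇌ LE2, settled at all times (1.290 L mol⁻¹)
    LE2 → J + LE (4.830 min⁻¹)
    E → Qi (0.01344 min⁻¹)
    E → J (0.006660 min⁻¹)

That spring share lies 0.70 percentage points below the noon end share, while a fit with the main steps alone puts it at 69.6%. The end share also serves the winter run, which reaches a quarter of its charge at 12.9 min. With f at 62.7% and the gap shrinking by equal fractions, half should come at 40.5 min. The winter run reaches half of its charge at 40.0 min.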